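(The runs were generated by integration for substances that don't exist.)

Read the two runs as one question: what stops the product?

in all of them: left-handed substrate 0.10 M; right-handed substrate 0.10 M

| flask | reagent | temperature | remark | time |
|---|---|---|---|---|
| Wednesday's | 0.20 M | 90 °C | the very flask that is asked about, followed so far |  |
| Saturday's | 0.20 M | 96 °C | run made earlier |  |
| flask | 0.200 M | 90 °C |  | 10 h |

- Wednesday's (time / h: left-handed product / %): 0.333: 7.7; 1.00: 12.9; 1.50: 16.1; 2.50: 18.0; 4.00: 19.1; 5.00: 21.4; 6.00: 21.3
- Saturday's (time / h: left-handed product / %): 0.333: 6.9; 1.00: 15.9; 1.50: 16.8; 2.50: 21.2; 4.00: 24.5; 5.00: 24.7; 6.00: 24.6

(scatter of a reading: 1 percentage point)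

- cedar: at 10 h add reagent, 50.0% of the amount charged, then wait 10 h
- oak: at 10 h raise the temperature by 20 K, then wait 10 h
- larch: change nothing and wait 10 h more
- alder: at 10 h take out 90% of the left-handed product then present, then wait 10 h

* left-handed product, in percent of the left-handed substrate and right-handed substrate together first charged, at 10 h
* which option adds most left-handed product ("none" when 2 percentage points or less is all one gets) (cedar / oak / larch / alder / none)
* left-handed product present, with what was taken out counted in, in percent of the left-handed substrate and right-handed substrate together first charged, after larch
* left-handed product present, with what was taken out counted in, in percent of the left-handed substrate and right-handed substrate together first charged, after alder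

- reagent is single-handed; left-handed substrate and right-handed substrate are mirror images of each other, charged as a racemate, each of them at the stated concentration
- removed left-handed product is counted in
- additions bring no volume worth counting
- the handed part of reagent does not stay in what it makes, so the products of the two hands are mirror images too

Wednesday's run is the asked flask itself, followed up to 6.00 h, so its last readings lead towards the answer, and they stand near 21.3%. But the left-handed substrate is 50.0% of the racemate, so this flask levels off short of what its left-handed substrate allows. Saturday's run, at 96 °C, levels off at 24.6%, and that step of 3.3 percentage points against a scatter of 1 point suggests that the plateau moves with temperature. A balance fits this, but so does a reagent shared between the product and some loss of its own. The runs do not separate these two, so the choice is a judgement, and my reckoning takes the loss of reagent, with reagent as the limiting reagent.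

Then count one reagent per product. Wednesday's 0.0426 M of left-handed product from 0.20 M of reagent gives 21.3%, and this is the reagent yield, the left-handed product at the plateau per reagent charged. So I expect this flask to stay near 21.3% at 10 h, and larch and alder to stay there too. Oak brings no new reagent, but cedar does, and at this yield you can expect 11 points from it, so I choose cedar.

The forecast parts from this. It gives 21.3%, then 21.2% after larch and 28.5% after alder, and it chooses oak, reasoning that “A temperature-dependent plateau suggests a reversible reaction”.

The flask gives 23.8% at 10 h, and the best option is cedar, which adds 14 points against my 11 points, while oak adds 1.1 points. Larch ends at 24.8% and alder at 24.8%, with what was taken out counted in. At 10.0 h the flask holds 1.52% of its charged reagent and 50.8% of its left-handed substrate.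

    2 reagent → self-condensation product (k = 0.0671 /M/min, Ea = 84.0 kJ/mol)
    reagent + left-handed substrate → left-handed product (k = 0.0527 /M/min, Ea = 98.0 kJ/mol)
    left-handed substrate ⇌ achiral form (K = 0.710, k = 0.0256 /min, Ea = 101 kJ/mol, ΔH = −21.0 kJ/mol)
    right-handed substrate ⇌ achiral form (K = 0.710, k = 0.0256 /min, Ea = 101 kJ/mol, ΔH = −21.0 kJ/mol)
    reagent + right-handed substrate → right-handed product (k = 0.0148 /M/min, Ea = 99.0 kJ/mol)
    (constants at 90 °C)

The reagent yield, read as 21.3% on Wednesday's run, comes to 23.8% on this flask at 10 h. On the neighbouring flask charged with 0.50 M of reagent it is lower, at 12.8%, from 31.9% of left-handed product.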